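## Structural features

The target is a 5,7,4'-trihydroxyflavone (rings A, C and B) whose C8 carries a 2-carboxy-1-phenylethyl chain. The only stereocentre is C3 of the propanoic acid. It bears hydrogen, phenyl, the CH2CO2H arm and C8 of ring A, and it is R. No other stereocentre stands next to it, so it must be set by a catalyst or reagent and cannot be relayed.

Ring A is a phloroglucinol core substituted everywhere except C6. Its three oxygens have three roles: O1 in ring C, the chelated O5–H, and O7–H beside the chain.

Three points are fragile:
- the γ-(2-hydroxyaryl) acid closes to the six-membered O7 lactone under acid or heat;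
- the electron-rich ring A can lose the benzylic substituent by ipso protonation in strong acid, which would erode the configuration;
- the free polyphenol is sensitive to air in base.

The real difficulty is twofold: the enantioselective formation of a methine that carries two aryl groups of similar size, and the regiochemistry of ring C on a phloroglucinol (8- versus 6-substitution).

The key step exploits the lactone form. There C1 of the chain is a single carbon bridging C2 and O7, so it can be carbon monoxide placed between the terminal CH2 of a 1,1-diarylethylene and an ortho phenol. The hydrogen delivered to the diaryl carbon creates the stereocentre. The alkene precursor has two equivalent ortho hydroxyls and a para methoxy group, so the lactonisation has no regiochemical choice and leaves the three ring A oxygens distinguishable.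

## Logic of the disconnections

**15 to 14.** The O7–C1 ester bond is closed in the retrosynthetic sense, turning 15 into 14. The lactone is the form in which the chain is born in the key step, and in it the acid and the neighbouring hydroxyl mask each other. The gain is one functional group fewer to protect. The forward step must be a hydrolysis mild enough for a polyphenol, with a work-up that does not let the ring close again.

**14 to 13.** The O–CH3 bonds at O5 and O4' are restored, giving 13. Methyl is the ether most certain to survive an organomagnesium reagent, 6 with hydrogen over palladium, a boron Lewis acid, hydroxide and a hot oxidising medium. The forward step must cleave two aryl methyl ethers without breaking the benzylic C–aryl bond.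

**13 to 12.** The O1–C2 bond of ring C is cut and two hydrogens are returned to C2–C3, giving 12. This removes ring C. The forward oxidative cyclisation can only use the single free phenol ortho to the enone, so ring C can form in one sense only.

**12 to 8 and 9.** The Cα=Cβ bond of the enone is cut (aldol condensation), which removes ring B and three carbons. The forward step uses hydroxide, which opens the lactone; 10 and 11 form in the flask and the lactone must reclose on the correct oxygen. The opening is also useful: in 10 the two free positions of ring A are equivalent, so the site of the preceding acylation is not critical.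

**8 to 7.** The aryl–acetyl bond at C6 is cut. The forward step is an acylation ortho to the free phenol, which must leave the stereocentre and the lactone intact.

**7 to 5 and 6.** The C2–C3 bond, the O1–C2 bond and the C4–H bond of 7 are cut. This removes the ring, the stereocentre and the carbonyl carbon at once and leaves an achiral, locally symmetric alkene and 6. The forward step needs anti-Markovnikov addition of a palladium hydride to one enantioface of a 1,1-diarylethylene. Compound 5 is used with both hydroxyls free: protecting one would destroy the equivalence, and protecting both would remove the nucleophile.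

**5 to 2 and 3, through 4.** The C=CH2 bond is traced to dehydration of 4, and the C–CH3 bond of 4 to addition of 3 to the ketone of 2. The ketone has no enolisable hydrogen. The forward step must overcome the low electrophilicity of a doubly deprotonated ortho-hydroxy ketone and must avoid acid-induced oligomerisation of 5.

**2 to 1.** The O–CH3 bond at the para oxygen is cut. The forward step must methylate the one hydroxyl that is not beside the carbonyl group.

## Other disconnections considered

**Alternative 1:** The cut is at O1–C8a and C4–C4a, so ring A arrives as an aryne and rings B and C as 3-(4-methoxyphenyl)propiolic acid A2.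

- Forward key step: a fluoride source releases the 4a,8a-aryne from the ortho-silyl aryl triflate A1, tert-butyl (R)-3-[4,6-dimethoxy-2-(trifluoromethylsulfonyloxy)-3-(trimethylsilyl)phenyl]-3-phenylpropanoate. The carboxylate of A2 adds through oxygen, the aryl anion attacks the carbonyl, and the four-membered intermediate opens to the ortho-hydroxyaryl ynone A3, tert-butyl (R)-3-{2-hydroxy-4,6-dimethoxy-3-[3-(4-methoxyphenyl)propioloyl]phenyl}-3-phenylpropanoate. A3 would later close to the flavone by 6-endo-dig addition of the phenol.
- In favour: the methoxy group on C5 polarises the aryne so that oxygen adds at C8a and the acyl group ends on C4a, which is the required sense. A3 is already at the oxidation level of the flavone, so no oxidant and no strong base are needed. The tert-butyl ester removes any acid-or-lactone ambiguity. On the ring C end game this alternative is the better of the two.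
- Against: the step forms neither a ring nor the stereocentre, which would have to come from a separate asymmetric reaction (for instance a conjugate arylation of a cinnamate) before A1 is built. A1 is a pentasubstituted benzene whose silyl triflate must be installed on a ring that already carries the chain. The phloroglucinol oxygen at C8a is discarded as triflate and then brought back from the acid. C8a is flanked by the branched benzylic group, so sterics oppose the electronic preference. Aryne additions of acids can stop at simple O-arylation, and a propiolic acid can lose CO2 when heated.
- Comparison: on structure, the chosen plan gets ring A from a symmetric precursor, whereas A1 needs all six positions differentiated in advance. On mechanism, both end with an acyl group captured next to a phenol oxygen; aryne insertion into acids is an established reaction type while the chosen key step is not, so the alternative is the better on precedent. The chosen step, however, also sets the stereocentre and a ring. On step economy, the alternative is estimated at well over twelve steps against eight.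

**Alternative 2:** The cut runs through ring A (C5–C6, C7–C8 and C4a–C5), so ring A is assembled on a finished stereocentre from the cyclobutenone A4, methyl (R)-3-[2-(benzyloxy)-4-oxocyclobut-1-en-1-yl]-3-phenylpropanoate, and ethoxyacetylene A5.

- Forward key step: heating opens A4 to a vinylketene, which adds A5 in a [2+2] sense. The new cyclobutenone opens to a dienylketene, and 6π electrocyclisation with tautomerisation gives the phenol A6, methyl (R)-3-[2-(benzyloxy)-6-ethoxy-4-hydroxyphenyl]-3-phenylpropanoate.
- In favour: the substitution pattern of ring A follows from the pericyclic sequence and not from substitution rules. The three oxygens emerge with three different substituents, which equals the differentiation reached in 7. The conditions are neutral and thermal, so the stereocentre is safe. The aryl–C(stereocentre) bond needs no electrophilic substitution.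
- Against: the stereocentre must be set earlier in an aliphatic precursor and carried through the synthesis of a 2-substituted 3-alkoxycyclobutenone, which is itself several steps. A4 is a vinylogous ester and should open only at high temperature. A5 is volatile and sensitive. After the key step, ring C must still be built in full. The acyl group must enter at C4a, but C4a and C6 are both ortho to the free C5 hydroxyl and differ only by a benzyl versus an ethyl ether neighbour; acylation at C6 leads to the 6-substituted flavone. An ethyl ether must also be cleaved at the end.
- Comparison: on structure, the alternative differentiates the oxygens by construction and the chosen plan by symmetry, and the two are equal up to the key step; afterwards the chosen plan is safer, because lactone opening makes the acylation site irrelevant. On mechanism, the benzannulation is known chemistry and the better on precedent, but it solves ring A, which is the easy part here, and leaves the stereocentre to another reaction. On step economy it is clearly longer.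

**Alternative 3:** The cut is the C2=C3 bond of ring C.

- Forward key step: the acyl-stabilised ylide A7, (R)-7-methoxy-2-oxo-4-phenyl-6-[(triphenylphosphoranylidene)acetyl]chroman-5-yl 4-methoxybenzoate, attacks the ester carbonyl on the neighbouring oxygen in an intramolecular Wittig reaction. Loss of the phosphine oxide gives A8, which is the same compound as 13.
- In favour: ring C closes at the right oxidation level under weakly basic, non-oxidising conditions, and the lactone is never opened. The regiochemistry is fixed by which oxygen carries the aroyl group. On mildness towards the lactone and the stereocentre it is the better end game than steps 5 and 6.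
- Against: it addresses only ring C. The stereocentre and the ring A pattern must come from elsewhere, most sensibly from 7 and 8. From 8, A7 needs α-halogenation of the methyl ketone (with ring halogenation at the electron-rich C8 as a competitor), phosphonium salt formation, O-aroylation and ylide generation: about four operations in place of two. Stabilised ylides add to ester carbonyls only on heating, and a stoichiometric phosphine oxide is formed.
- Comparison: on structure it is equal, since it reaches the same intermediate. On mechanism, the ester Wittig closure is known, and so is the aldol and oxidative cyclisation sequence. On step economy it is about two steps longer. It competes with the end game and not with the key step.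

Key step: step 3

Assumptions and remarks on the chemistry:
- The sense of induction of a chiral diphosphine in this hydropalladation cannot be predicted with confidence. The ligand enantiomer that gives the R lactone is taken to be found in a first screen of both antipodes, and the route is written for that enantiomer.
- In 7, 8 and 10 to 15 the priority order at the stereocentre is oxygenated aryl > phenyl > CH2 > H, so the descriptor R denotes the same spatial arrangement throughout.
- Compounds 10 and 11 exist in the flask as potassium salts and are listed as the neutral acids.

Step 1
Reactants: 1 2,4,6-trihydroxybenzophenone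
Product: 2 2,6-dihydroxy-4-methoxybenzophenone
Conditions: Me2SO4 (1.0 equiv), K2CO3 (1.0 equiv), acetone, rt
Reagents that add atoms: dimethyl sulfate, COS(=O)(=O)OC
Why: Williamson O-methylation; the 4-hydroxyl is the most acidic (para to the carbonyl) and the only one neither hydrogen-bonded to nor crowded by the benzoyl group, so with one equivalent of base and alkylating agent it should react first, and any over-methylated material is removed by chromatography.

Step 2
Reactants: 2 2,6-dihydroxy-4-methoxybenzophenone; 3 methylmagnesium bromide
Product: 5 5-methoxy-2-(1-phenylvinyl)benzene-1,3-diol, via tertiary carbinol 4 (not isolated)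
Conditions: MeMgBr (5 equiv), THF, 0 °C to 50 °C; aq. NH4Cl; then PPTS (5 mol%), toluene, 60 °C
Reagents that add atoms: none
Why: Grignard 1,2-addition to an ortho-hydroxybenzophenone followed by acid-catalysed E1 dehydration; two equivalents of 3 deprotonate the phenols, the magnesium phenoxide chelates and activates the ketone, which has no enolisable hydrogen, and the doubly ortho-hydroxylated tertiary benzylic alcohol 4 ionises with a trace of weak acid (ortho-quinone methide character) and can lose a proton only from the methyl group, so a single alkene should form.

Step 3
Reactants: 5 5-methoxy-2-(1-phenylvinyl)benzene-1,3-diol; 6 carbon monoxide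
Product: 7 (R)-5-hydroxy-7-methoxy-4-phenylchroman-2-one
Conditions: Pd(OAc)2 (5 mol%), DIOP (6 mol%, enantiomer giving R), CO/H2 (4:1, 40 bar), toluene, 90 °C
Reagents that add atoms: none
Why: Proposed new method: Pd(OAc)2, the diphosphine, CO and H2 should give a divalent palladium hydride, to which the alkene of 5 adds with palladium on the terminal CH2 and hydrogen on the diaryl carbon, because the alternative tertiary dibenzylic alkylpalladium is too crowded to take up CO and can only revert by β-hydride elimination. CO (6) then inserts into the primary Pd–C bond and one of the two ortho phenols attacks the acyl carbon, which releases 7 and regenerates the hydride. The ring closes by a 6-exo-trig acyl substitution at the acylpalladium (equivalently, C–O reductive elimination from an aryloxy acyl complex), forming C2–C3 and O1–C2 of 7. The closest known reaction type is the palladium-catalysed cyclocarbonylation of 2-(1-methylvinyl)phenols, 2-allylphenols and 2-vinylanilines under CO/H2 to lactones and lactams, which has enantioselective variants with DIOP-type ligands; new here is a 1,1-diarylethylene, where the catalyst must tell two aryl groups apart instead of aryl from methyl. The stereocentre C4 is created when hydride is delivered to one enantioface of the alkene and is controlled by the chiral diphosphine on palladium; if hydropalladation is reversible, the same ligand controls which diastereomeric alkylpalladium inserts CO faster. The two aryl groups differ more than their size suggests: the 2,6-dihydroxyaryl ring is twisted out of the alkene plane and can bind palladium through a phenol oxygen, whereas phenyl stays conjugated and cannot. No regioselectivity between the hydroxyls is needed, since they are equivalent in 5, and the substrate has no allylic hydrogen, so it cannot isomerise. Chemoselectivity against plain hydrogenation and against acid-induced dimerisation of the electron-rich alkene is addressed by the CO-rich gas mixture and by the absence of any Brønsted acid co-catalyst.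

Step 4
Reactants: 7 (R)-5-hydroxy-7-methoxy-4-phenylchroman-2-one
Product: 8 (R)-6-acetyl-5-hydroxy-7-methoxy-4-phenylchroman-2-one
Conditions: Ac2O (1.5 equiv), BF3·OEt2 (3 equiv), ClCH2CH2Cl, 60 °C; then aq. NaOAc
Reagents that add atoms: acetic anhydride, CC(=O)OC(C)=O
Why: Lewis-acid-mediated Friedel–Crafts (Fries-type) ortho-acetylation of a phenol; the boron-bound 5-hydroxyl directs the acyl group to C6, where the product is stabilised as a chelate and is deactivated against a second acylation, and the stereocentre is not involved. Acylation at C8 instead would be corrected in step 5, because opening of the lactone makes the two sites equivalent.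

Step 5
Reactants: 8 (R)-6-acetyl-5-hydroxy-7-methoxy-4-phenylchroman-2-one; 9 4-methoxybenzaldehyde
Product: 12 (R,E)-5-hydroxy-7-methoxy-6-[3-(4-methoxyphenyl)prop-2-enoyl]-4-phenylchroman-2-one, via ring-opened keto acid 10 (not isolated), via chalcone acid 11 (not isolated)
Conditions: KOH (50% aq., 10 equiv), EtOH, 0 °C to rt, N2; 2 M HCl to pH 2; then TsOH·H2O (5 mol%), toluene–THF, 60 °C
Reagents that add atoms: none
Why: Claisen–Schmidt aldol condensation; hydroxide first opens the aryl lactone to 10, whose methyl ketone enolate condenses with the non-enolisable aldehyde 9 and dehydrates (E1cB) to the thermodynamically preferred E enone 11. Acid then recloses the lactone on the hydroxyl that is not hydrogen-bonded to the ketone, which gives 12, the more stable lactone because it keeps the chelate; the stereocentre is not α to a carbonyl and has no acidic hydrogen under these conditions.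

Step 6
Reactants: 12 (R,E)-5-hydroxy-7-methoxy-6-[3-(4-methoxyphenyl)prop-2-enoyl]-4-phenylchroman-2-one
Product: 13 (R)-5-methoxy-2-(4-methoxyphenyl)-10-phenyl-9,10-dihydro-4H,8H-pyrano[2,3-f]chromene-4,8-dione
Conditions: I2 (10 mol%), DMSO, 120 °C
Reagents that add atoms: none
Why: Iodine-catalysed oxidative cyclisation of a 2'-hydroxychalcone to a flavone with DMSO as terminal oxidant; the chelated 5-hydroxyl is the only free phenol ortho to the enone, so it adds in a 6-endo sense and the ring is dehydrogenated in one possible orientation only, while the lactone, the methyl ethers and the non-enolisable stereocentre should tolerate the conditions.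

Step 7
Reactants: 13 (R)-5-methoxy-2-(4-methoxyphenyl)-10-phenyl-9,10-dihydro-4H,8H-pyrano[2,3-f]chromene-4,8-dione
Product: 14 (R)-5-hydroxy-2-(4-hydroxyphenyl)-10-phenyl-9,10-dihydro-4H,8H-pyrano[2,3-f]chromene-4,8-dione
Conditions: BBr3 (8 equiv), CH2Cl2, −78 °C to rt; ice–water
Reagents that add atoms: none
Why: Lewis-acid cleavage of aryl methyl ethers (bromide attacks the methyl group of the boron-bound ether in an SN2 step); the 5-methoxy group peri to the carbonyl should go first with chelation help and the 4'-methoxy group at room temperature. Ring A is deactivated by the pyranone and the lactone, which protects the benzylic C–aryl bond, and a lactone opened by the reagent would reclose on acidic work-up or be hydrolysed in step 8 anyway.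

Step 8
Reactants: 14 (R)-5-hydroxy-2-(4-hydroxyphenyl)-10-phenyl-9,10-dihydro-4H,8H-pyrano[2,3-f]chromene-4,8-dione
Product: 15 (R)-3-[5,7-dihydroxy-2-(4-hydroxyphenyl)-4-oxo-4H-chromen-8-yl]-3-phenylpropanoic acid
Conditions: LiOH·H2O (6 equiv), THF–H2O (degassed), 0 °C to rt; then cold 1 M HCl to pH 3–4
Reagents that add atoms: lithium hydroxide, [Li+].[OH-]
Why: Saponification of an aryl ester (the lactone), which is fast because the leaving group is the stabilised 7-phenoxide of a flavone; the stereocentre is β to the carboxylate and not acidic, and cold acidification only to pH 3–4 with extraction without heating should keep the hydroxy acid from closing again, helped by the low nucleophilicity of the 7-hydroxyl.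

## Compound list

1 | 2,4,6-trihydroxybenzophenone | O=C(c1ccccc1)c1c(O)cc(O)cc1O | starting material
2 | 2,6-dihydroxy-4-methoxybenzophenone | COc1cc(O)c(C(=O)c2ccccc2)c(O)c1 | intermediate
3 | methylmagnesium bromide | C[Mg]Br | starting material
4 | 2-(1-hydroxy-1-phenylethyl)-5-methoxybenzene-1,3-diol (racemic) | CC(O)(c1ccccc1)c1c(O)cc(OC)cc1O | intermediate (not isolated)
5 | 5-methoxy-2-(1-phenylvinyl)benzene-1,3-diol | C=C(c1ccccc1)c1c(O)cc(OC)cc1O | intermediate
6 | carbon monoxide | [C-]#[O+] | starting material
7 | (R)-5-hydroxy-7-methoxy-4-phenylchroman-2-one | O=C1C[C@H](c2ccccc2)c2c(O)cc(OC)cc2O1 | intermediate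
8 | (R)-6-acetyl-5-hydroxy-7-methoxy-4-phenylchroman-2-one | O=C1C[C@H](c2ccccc2)c2c(O)c(C(C)=O)c(OC)cc2O1 | intermediate
9 | 4-methoxybenzaldehyde | COc1ccc(C=O)cc1 | starting material
10 | (R)-3-(3-acetyl-2,6-dihydroxy-4-methoxyphenyl)-3-phenylpropanoic acid | O=C(O)C[C@H](c1ccccc1)c1c(O)c(C(C)=O)c(OC)cc1O | intermediate (not isolated)
11 | (R,E)-3-{2,6-dihydroxy-4-methoxy-3-[3-(4-methoxyphenyl)prop-2-enoyl]phenyl}-3-phenylpropanoic acid | O=C(O)C[C@H](c1ccccc1)c1c(O)c(C(=O)/C=C/c2ccc(OC)cc2)c(OC)cc1O | intermediate (not isolated)
12 | (R,E)-5-hydroxy-7-methoxy-6-[3-(4-methoxyphenyl)prop-2-enoyl]-4-phenylchroman-2-one | O=C1C[C@H](c2ccccc2)c2c(O)c(C(=O)/C=C/c3ccc(OC)cc3)c(OC)cc2O1 | intermediate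
13 | (R)-5-methoxy-2-(4-methoxyphenyl)-10-phenyl-9,10-dihydro-4H,8H-pyrano[2,3-f]chromene-4,8-dione | O=C1C[C@H](c2ccccc2)c2c(O1)cc(OC)c1c(=O)cc(-c3ccc(OC)cc3)oc21 | intermediate
14 | (R)-5-hydroxy-2-(4-hydroxyphenyl)-10-phenyl-9,10-dihydro-4H,8H-pyrano[2,3-f]chromene-4,8-dione | O=C1C[C@H](c2ccccc2)c2c(O1)cc(O)c1c(=O)cc(-c3ccc(O)cc3)oc21 | intermediate
15 | (R)-3-[5,7-dihydroxy-2-(4-hydroxyphenyl)-4-oxo-4H-chromen-8-yl]-3-phenylpropanoic acid | O=C(O)C[C@H](c1ccccc1)c1c(O)cc(O)c2c(=O)cc(-c3ccc(O)cc3)oc12 | target

## Step count and least certain steps

Total: 8 steps. Longest linear sequence: 8 steps, from 1 to 15; compounds 3, 6 and 9 are purchased.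

**Step 3 (key step).** The most likely failure is poor enantioface discrimination, because the catalyst must distinguish two aryl groups on the same alkene carbon at the moment of hydride transfer. The next concerns are slow hydropalladation of a hindered, conjugated 1,1-diarylethylene and competing hydrogenation of the alkene. The fallback sets out from 5 and returns at 7 using known reaction types. Compound 5 is carboxylated at the vinyl C–H bond with CO2 (1 atm), Pd(OAc)2 and Cs2CO3 in diglyme at 100 °C, the known lactonisation of 2-(1-arylvinyl)phenols, to give 5-hydroxy-7-methoxy-4-phenyl-2H-chromen-2-one F1. The C3–C4 double bond of F1 is then reduced by the known asymmetric 1,4-reduction of 4-arylcoumarins with CuH, generated from Cu(OAc)2·H2O, DTBM-SEGPHOS (the enantiomer that gives R) and diethoxymethylsilane with t-BuOH in toluene. The free phenol is silylated in the flask and released on work-up, which gives 7.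

**Step 2.** Addition may be sluggish because the ketone reacts as a doubly deprotonated, chelated and electron-rich species. The acid used for dehydration can also start oligomerisation of the electron-rich alkene. The fallback sets out from 2 and returns at 5. Both phenols are allylated (allyl bromide, K2CO3, DMF, 60 °C) to give [2,6-bis(allyloxy)-4-methoxyphenyl](phenyl)methanone F2. The now neutral ketone is methylenated by a Wittig reaction (Ph3PCH3Br, KOtBu, THF, reflux) to 1,3-bis(allyloxy)-5-methoxy-2-(1-phenylvinyl)benzene F3. The allyl groups are removed under neutral conditions with Pd(PPh3)4 and morpholine in THF, which gives 5 without any acid.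

**Step 4.** Forcing Lewis-acid conditions could erode the configuration through reversible heterolysis of the benzylic C–aryl bond after ipso protonation, or could cleave the lactone and cause multiple acylation. The fallback sets out from 7 and rejoins the route at 10 inside step 5. The lactone is opened with NaOMe in MeOH at 0 °C to methyl (R)-3-(2,6-dihydroxy-4-methoxyphenyl)-3-phenylpropanoate F4, in which the two free ring positions are equivalent and the ring is a far better nucleophile. A Hoesch reaction (MeCN, ZnCl2, HCl gas, Et2O, 0 °C) gives the ketiminium salt methyl (R)-3-[2,6-dihydroxy-3-(1-iminoethyl)-4-methoxyphenyl]-3-phenylpropanoate hydrochloride F5. Warm water hydrolyses it to methyl (R)-3-(3-acetyl-2,6-dihydroxy-4-methoxyphenyl)-3-phenylpropanoate F6. F6 is taken directly into the KOH of step 5, where the ester is saponified to 10.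

**Step 5.** Enolisation and condensation may be slow, because in the flask the ketone is part of a trianion with ortho and para phenoxides. Hydroxide can meanwhile consume the aldehyde by disproportionation, and the lactone could reclose on the wrong hydroxyl. The fallback sets out from 7 and returns at 12, replacing steps 4 and 5 by one Friedel–Crafts acylation with (E)-3-(4-methoxyphenyl)acryloyl chloride and BF3·OEt2 in ClCH2CH2Cl at 50 °C. The enone is then introduced directly ortho to the phenol, with no base and with the lactone closed throughout; premature ring closure of the enone by the phenol would be harmless, since step 6 takes both forms to the flavone.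

**Step 8.** The hydroxy acid may reclose to the lactone during acidification or concentration, and the polyphenolate may oxidise in air. The fallback sets out from 14 and returns at 15. The lactone is opened with allyl alcohol and K2CO3 at room temperature to allyl (R)-3-[5,7-dihydroxy-2-(4-hydroxyphenyl)-4-oxo-4H-chromen-8-yl]-3-phenylpropanoate F7. The allyl ester is cleaved under neutral conditions (Pd(PPh3)4, PhSiH3, CH2Cl2, then water), so the acid is released without passing through strongly acidic or strongly basic water.

## Further compounds

F1 | step 3 | 5-hydroxy-7-methoxy-4-phenyl-2H-chromen-2-one | O=c1cc(-c2ccccc2)c2c(O)cc(OC)cc2o1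
F2 | step 2 | [2,6-bis(allyloxy)-4-methoxyphenyl](phenyl)methanone | C=CCOc1cc(OC)cc(OCC=C)c1C(=O)c1ccccc1
F3 | step 2 | 1,3-bis(allyloxy)-5-methoxy-2-(1-phenylvinyl)benzene | C=CCOc1cc(OC)cc(OCC=C)c1C(=C)c1ccccc1
F4 | step 4 | methyl (R)-3-(2,6-dihydroxy-4-methoxyphenyl)-3-phenylpropanoate | COC(=O)C[C@H](c1ccccc1)c1c(O)cc(OC)cc1O
F5 | step 4 | methyl (R)-3-[2,6-dihydroxy-3-(1-iminoethyl)-4-methoxyphenyl]-3-phenylpropanoate hydrochloride | COC(=O)C[C@H](c1ccccc1)c1c(O)c(C(C)=[NH2+])c(OC)cc1O.[Cl-]
F6 | step 4 | methyl (R)-3-(3-acetyl-2,6-dihydroxy-4-methoxyphenyl)-3-phenylpropanoate | COC(=O)C[C@H](c1ccccc1)c1c(O)c(C(C)=O)c(OC)cc1O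
F0 | step 5 | none | none
F7 | step 8 | allyl (R)-3-[5,7-dihydroxy-2-(4-hydroxyphenyl)-4-oxo-4H-chromen-8-yl]-3-phenylpropanoate | C=CCOC(=O)C[C@H](c1ccccc1)c1c(O)cc(O)c2c(=O)cc(-c3ccc(O)cc3)oc12
A1 | alternative 1 | tert-butyl (R)-3-[4,6-dimethoxy-2-(trifluoromethylsulfonyloxy)-3-(trimethylsilyl)phenyl]-3-phenylpropanoate | CC(C)(C)OC(=O)C[C@H](c1ccccc1)c1c(OC)cc(OC)c([Si](C)(C)C)c1OS(=O)(=O)C(F)(F)F
A2 | alternative 1 | 3-(4-methoxyphenyl)propiolic acid | COc1ccc(C#CC(=O)O)cc1
A3 | alternative 1 | tert-butyl (R)-3-{2-hydroxy-4,6-dimethoxy-3-[3-(4-methoxyphenyl)propioloyl]phenyl}-3-phenylpropanoate | CC(C)(C)OC(=O)C[C@H](c1ccccc1)c1c(OC)cc(OC)c(C(=O)C#Cc2ccc(OC)cc2)c1O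
A4 | alternative 2 | methyl (R)-3-[2-(benzyloxy)-4-oxocyclobut-1-en-1-yl]-3-phenylpropanoate | COC(=O)C[C@H](c1ccccc1)C1=C(OCc2ccccc2)CC1=O
A5 | alternative 2 | ethoxyacetylene | C#COCC
A6 | alternative 2 | methyl (R)-3-[2-(benzyloxy)-6-ethoxy-4-hydroxyphenyl]-3-phenylpropanoate | COC(=O)C[C@H](c1ccccc1)c1c(OCC)cc(O)cc1OCc1ccccc1
A7 | alternative 3 | (R)-7-methoxy-2-oxo-4-phenyl-6-[(triphenylphosphoranylidene)acetyl]chroman-5-yl 4-methoxybenzoate | O=C1C[C@H](c2ccccc2)c2c(OC(=O)c3ccc(OC)cc3)c(C(=O)C=P(c3ccccc3)(c3ccccc3)c3ccccc3)c(OC)cc2O1
A8 | alternative 3 | (R)-5-methoxy-2-(4-methoxyphenyl)-10-phenyl-9,10-dihydro-4H,8H-pyrano[2,3-f]chromene-4,8-dione (identical with 13) | O=C1C[C@H](c2ccccc2)c2c(O1)cc(OC)c1c(=O)cc(-c3ccc(OC)cc3)oc21
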